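Ring A of the target is a cyclohexa-2,4-dienone frame (chromanone numbering) in which C6 is the only sp3 atom, so it is opened between C6 and C7 to an acyclic dienylketene (C7=C8, C8a=C4a, C5=C6). Step 16 makes this ketene from a β,γ-unsaturated acid and lets it close in one thermal six-electron electrocyclisation that forms C6–C7, ring A and the quaternary centre C6 at once. The acid 34 already carries every other stereocentre, a C8a=C4a enol ether with C8 and C5 cis that bears the ring B chain on O1, and a geometrically defined C5=C6 enol carbamate holding prenyl and cyclobutylmethyl; it comes from a Negishi union of a carbocupration-derived vinylzinc with a bromo enol ether.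

Key step: step 16

Remark 1: the quinine-derived catalyst of step 9 is taken to give the (R)-hemiester 19; if the induction runs the other way, its quinidine-derived pseudoenantiomer is used instead.
Remark 2: in step 16 the benzylic C–H is taken to lie in the diene plane next to O1, so that phenyl covers one face at C7 and the inward-turning cyclobutylmethyl group takes the other; this sense gives the C6 configuration of 42.
Remark 3: all descriptors were re-derived; the cyclobutane of 42 corresponds to (1S,5S)-verbenone and its 2,3-cis-dimethyl unit to the syn-aldol of the (S)-auxiliary, and descriptor changes along the route (for example 1S in 5, 1R in 33) are priority changes only.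
Remark 4: no acid-labile protecting group is used, because prenyl and the isopropenylcyclobutane do not tolerate strong acid; the C7 acid travels as a 2-(trimethylsilyl)ethyl ester and the side-chain acid as a methyl ester.

Step 1
Reactants: 1 (1S)-(−)-verbenone
Product: 2 (1S,3R)-3-acetyl-2,2-dimethylcyclobutane-1-carboxylic acid (cis-pinononic acid)
Conditions: RuCl3·xH2O (2 mol%), NaIO4 (4.1 equiv), CCl4/MeCN/H2O, rt
Reagents that add atoms: sodium periodate, [Na+].[O-]I(=O)(=O)=O
Why: Sharpless RuO4 cleavage of the enone C=C with oxidative loss of the former C3 as CO2 should leave both cyclobutane stereocentres untouched, so the cis-1,3 relationship of the bicycle is kept.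

Step 2
Reactants: 2 cis-pinononic acid
Product: 3 (1S,3S)-2,2-dimethyl-3-(prop-1-en-2-yl)cyclobutane-1-carboxylic acid
Conditions: Ph3PCH3Br (2.5 equiv), KOt-Bu (2.4 equiv), THF, 0 °C → rt
Reagents that add atoms: methyltriphenylphosphonium bromide, C[P+](c1ccccc1)(c1ccccc1)c1ccccc1.[Br-]
Why: Wittig methylenation of the methyl ketone on the carboxylate salt should proceed without epimerisation because the ring methine next to the ketone enolises slowly at low temperature.

Step 3
Reactants: 3 isopropenyl acid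
Product: 4 [(1S,3S)-2,2-dimethyl-3-(prop-1-en-2-yl)cyclobutyl]methanol
Conditions: LiAlH4, THF, 0 → 50 °C; aqueous NaOH work-up
Reagents that add atoms: none
Why: Hydride reduction of the carboxylic acid touches neither the isolated alkene nor a stereocentre.

Step 4
Reactants: 4 cyclobutylmethanol
Product: 5 (1S,3S)-1-(iodomethyl)-2,2-dimethyl-3-(prop-1-en-2-yl)cyclobutane
Conditions: I2, PPh3, imidazole, CH2Cl2, 0 °C → rt
Reagents that add atoms: iodine, II
Why: Appel iodination is an SN2 displacement at the primary carbon, so no cyclobutylcarbinyl cation and no ring expansion are expected.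

Step 5
Reactants: 6 2,2,2-tribromoethanol; 7 N,N-di(propan-2-yl)carbamoyl chloride
Product: 8 2,2,2-tribromoethyl N,N-di(propan-2-yl)carbamate
Conditions: Et3N, 4-(dimethylamino)pyridine (10 mol%), CH2Cl2, 40 °C
Reagents that add atoms: none
Why: Nucleophilic acyl substitution on the carbamoyl chloride under amine base avoids an alkoxide of the tribromo alcohol.

Step 6
Reactants: 8 tribromoethyl carbamate; 9 prenyl bromide
Product: 11 5-methylhex-4-en-1-yn-1-yl N,N-di(propan-2-yl)carbamate, via lithium (carbamoyloxy)acetylide 10 (not isolated)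
Conditions: n-BuLi (3.1 equiv), THF, −78 → −30 °C; CuI (10 mol%), 9, DMPU, −78 °C → rt
Reagents that add atoms: none
Why: A Corey–Fuchs-type sequence (bromine–lithium exchange, carbenoid 1,2-hydride shift, dehydrobromination, deprotonation) should give the hindered, base-stable acetylide, which copper-assisted SN2 alkylation converts into the skipped enyne.

Step 7
Reactants: 12 (S)-4-benzyl-3-propanoyloxazolidin-2-one; 13 acetaldehyde
Product: 16 (4S)-4-benzyl-3-[(2S,3R)-3-hydroxy-2-methylbutanoyl]oxazolidin-2-one, via boron enolate 14 (not isolated), via boron aldolate 15 (not isolated)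
Conditions: Bu2BOTf, i-Pr2NEt, CH2Cl2, −78 °C; 13, −78 → 0 °C; pH 7 buffer, MeOH, H2O2
Reagents that add atoms: none
Why: The Evans syn-aldol reaction proceeds through the (Z)-boron enolate and a Zimmerman–Traxler chair in which the auxiliary benzyl group blocks one enolate face, which sets the (2S,3R) pair.

Step 8
Reactants: 16 aldol imide
Product: 17 methyl (2S,3R)-3-hydroxy-2-methylbutanoate
Conditions: NaOMe (1.2 equiv), MeOH, 0 °C, 10 min; aqueous NH4Cl
Reagents that add atoms: sodium methoxide, C[O-].[Na+]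
Why: Methanolysis at the exocyclic imide carbonyl is fast at 0 °C, so the brief exposure should not cause retro-aldol cleavage or epimerisation.

Step 9
Reactants: 18 3-phenylglutaric anhydride
Product: 19 (3R)-5-oxo-3-phenyl-5-[2-(trimethylsilyl)ethoxy]pentanoic acid
Conditions: 2-(trimethylsilyl)ethanol (3 equiv), hydroquinine anthraquinone-1,4-diyl diether [(DHQ)2AQN] (20 mol%), Et2O, −30 °C
Reagents that add atoms: 2-(trimethylsilyl)ethanol, C[Si](C)(C)CCO
Why: Cinchona-alkaloid-catalysed desymmetrising alcoholysis delivers the primary alcohol to one enantiotopic carbonyl of the prochiral anhydride and so sets the benzylic centre.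

Step 10
Reactants: 19 hemiester; 20 bromoacetyl bromide
Product: 23 (3R)-6-bromo-5-oxo-3-phenyl-4-{[2-(trimethylsilyl)ethoxy]carbonyl}hexanoic acid (C4 epimers), via ketene silyl acetal 21 (not isolated), via trimethylsilyl ester 22 (not isolated)
Conditions: LiN(i-Pr)2 (2.2 equiv), THF, −78 °C; Me3SiCl (2.3 equiv), −78 → 0 °C; 20, CH2Cl2, 0 °C → rt; aqueous NaHCO3, then pH 4 buffer
Reagents that add atoms: none
Why: Only the ester arm is enolised beside the carboxylate, and Claisen-type C-acylation of its ketene silyl acetal by the acid bromide attaches C8a and C4a to C8 without a basic medium that would cyclise the γ-bromo keto ester.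

Step 11
Reactants: 23 bromo keto acid
Product: 24 methyl (3R)-6-bromo-5-oxo-3-phenyl-4-{[2-(trimethylsilyl)ethoxy]carbonyl}hexanoate (C4 epimers)
Conditions: Me3SiCHN2, PhMe/MeOH (4:1), 0 °C
Reagents that add atoms: (trimethylsilyl)diazomethane, C[Si](C)(C)C=[N+]=[N-]
Why: Diazoalkane methylation of the carboxylic acid is neutral and much faster than any reaction at the keto ester or the bromide.

Step 12
Reactants: 24 bromo keto diester
Product: 26 methyl (3S)-6-bromo-3-phenyl-4-{[2-(trimethylsilyl)ethoxy]carbonyl}hexa-4,5-dienoate (both allene diastereomers), via enol triflate 25 (not isolated)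
Conditions: LiN(SiMe3)2 (2.2 equiv), THF, −78 °C; Tf2O (1.1 equiv), −78 → −20 °C
Reagents that add atoms: none
Why: O-triflation of the keto ester enolate followed by 1,2-elimination of triflate with loss of a CH2Br proton is the established one-pot route from 2-substituted β-keto esters to 2,3-allenoates.

Step 13
Reactants: 26 bromoallenoate; 17 methyl (2S,3R)-3-hydroxy-2-methylbutanoate
Product: 27 methyl (3R,5E)-6-bromo-5-{[(2R,3S)-4-methoxy-3-methyl-4-oxobutan-2-yl]oxy}-3-phenyl-4-{[2-(trimethylsilyl)ethoxy]carbonyl}hex-5-enoate (C4 epimers; bromine cis to C4)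
Conditions: 17 (3 equiv), 1,4-diazabicyclo[2.2.2]octane (20 mol%), CH2Cl2, 0 °C → rt
Reagents that add atoms: none
Why: In this amine-catalysed oxa-Michael addition the alcohol attacks the central allene carbon in the plane of the terminal substituents from the hydrogen side, anti to bromine, and kinetic α-protonation keeps the new enol ether out of conjugation, so bromine ends cis to the carbon that becomes C8.

Step 14
Reactants: 5 cyclobutylmethyl iodide; 11 ynol carbamate; 27 bromo enol ether
Product: 33 2-(trimethylsilyl)ethyl (3E,5E)-5-{[di(propan-2-yl)carbamoyl]oxy}-6-{[(1R,3S)-2,2-dimethyl-3-(prop-1-en-2-yl)cyclobutyl]methyl}-3-{[(2R,3S)-4-methoxy-3-methyl-4-oxobutan-2-yl]oxy}-2-[(1R)-3-methoxy-3-oxo-1-phenylpropyl]-9-methyldeca-3,5,8-trienoate (C2 epimers), via alkyllithium 28 (not isolated), via alkylmagnesium bromide 29 (not isolated), via alkylcopper 30 (not isolated), via vinylcopper 31 (not isolated), via vinylzinc bromide 32 (not isolated)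
Conditions: 5, t-BuLi (2.1 equiv), Et2O, −78 °C; MgBr2·OEt2; CuBr·SMe2, −40 °C; 11 (1.1 equiv), −40 → −20 °C; ZnBr2, THF; 27 (0.8 equiv), Pd2(dba)3 (2.5 mol%), 2-dicyclohexylphosphino-2′,6′-dimethoxybiphenyl (10 mol%), rt → 45 °C
Reagents that add atoms: none
Why: The alkylcopper adds syn across the ynol carbamate with copper on the oxygen-bearing carbon (carbamate chelation), which places cyclobutylmethyl cis to the metal, and transmetallation to zinc followed by stereoretentive Negishi coupling joins C5 to C4a with both alkene geometries fixed.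

Step 15
Reactants: 33 triene ester
Product: 34 (3E,5E)-5-{[di(propan-2-yl)carbamoyl]oxy}-6-{[(1R,3S)-2,2-dimethyl-3-(prop-1-en-2-yl)cyclobutyl]methyl}-3-{[(2R,3S)-4-methoxy-3-methyl-4-oxobutan-2-yl]oxy}-2-[(1R)-3-methoxy-3-oxo-1-phenylpropyl]-9-methyldeca-3,5,8-trienoic acid (C2 epimers)
Conditions: tris(dimethylamino)sulfonium difluorotrimethylsilicate (TASF, 1.5 equiv), DMF, 0 °C → rt; pH 6 phosphate buffer, cold non-acidic work-up
Reagents that add atoms: none
Why: Fluoride-induced β-elimination of the 2-(trimethylsilyl)ethyl ester frees the C7 acid under nearly neutral conditions that spare the methyl esters, the enol carbamate and the acid-labile dienol ether.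

Step 16
Reactants: 34 dienoic acid
Product: 37 (6S)-5-{[di(propan-2-yl)carbamoyl]oxy}-6-{[(1R,3S)-2,2-dimethyl-3-(prop-1-en-2-yl)cyclobutyl]methyl}-3-{[(2R,3S)-4-methoxy-3-methyl-4-oxobutan-2-yl]oxy}-2-[(1S)-3-methoxy-3-oxo-1-phenylpropyl]-6-(3-methylbut-2-en-1-yl)cyclohexa-2,4-dien-1-one, via acid chloride 35 (not isolated), via dienylketene 36 (not isolated)
Conditions: 1-chloro-N,N,2-trimethylprop-1-en-1-amine (1.1 equiv), CH2Cl2, 0 °C; then i-Pr2NEt (3 equiv), PhMe (0.01 M), 0 → 60 °C
Reagents that add atoms: none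
Why: The chloroenamine converts the acid into acid chloride 35 without free HCl, and i-Pr2NEt removes the C8 proton (α to the acyl group and allylic) to give dienylketene 36, which erases the C8 centre. Ketene 36 is a hexatriene with a cis central double bond whose sp carbon C7 lies within bonding distance of C6, and it should close ring A by a thermal disrotatory six-electron electrocyclisation that forms C6–C7; the closest known reactions are the last ring closure of the Danheiser benzannulation and the thermal reverse of the Barton–Quinkert photo-opening of cyclohexa-2,4-dienones. Because C6 carries two carbon substituents the product cannot tautomerise to a phenol and stays at dienone 37. The new stereocentre C6 is controlled by the alkene geometry from the syn-carbocupration (cyclobutylmethyl is the inward group) together with the sense of rotation, which the benzylic centre on C8 biases as stated in remark 2. The step needs the C8a=C4a bond with C8 and C5 cis, preset by the stereoretentive coupling of bromide 27, and ketene closure faster than intermolecular trapping, which high dilution and the absence of nucleophiles should secure.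

Step 17
Reactants: 37 dienone
Product: 39 (6S)-6-{[(1R,3S)-2,2-dimethyl-3-(prop-1-en-2-yl)cyclobutyl]methyl}-5-hydroxy-3-{[(2R,3S)-4-methoxy-3-methyl-4-oxobutan-2-yl]oxy}-2-[(1S)-3-methoxy-3-oxo-1-phenylpropyl]-6-(3-methylbut-2-en-1-yl)cyclohexa-2,4-dien-1-one, via zirconium enolate 38 (not isolated)
Conditions: Cp2Zr(H)Cl (2 equiv), THF, 0 °C → rt, 30 min; aqueous NH4Cl
Reagents that add atoms: none
Why: Hydrozirconation of the carbamate carbonyl and collapse of the hemiaminal (the reductive O-carbamate cleavage known for aryl carbamates) should release the C5 enolate and a formamide faster than esters, the hindered C7 ketone or the 1,1-disubstituted alkene react.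

Step 18
Reactants: 39 ring A enol
Product: 41 methyl (3S)-3-[(2R,3S,6R)-6-{[(1R,3S)-2,2-dimethyl-3-(prop-1-en-2-yl)cyclobutyl]methyl}-4-hydroxy-2,3-dimethyl-6-(3-methylbut-2-en-1-yl)-5,7-dioxo-3,5,6,7-tetrahydro-2H-chromen-8-yl]-3-phenylpropanoate, via sodium enolate 40 (not isolated)
Conditions: NaH (1.05 equiv), THF, 0 → 50 °C; aqueous NH4Cl
Reagents that add atoms: none
Why: In this Dieckmann-type intramolecular Claisen condensation C4a of the stabilised enolate attacks the O1-tethered methyl ester (six-membered ring B), and with one equivalent of base the medium never holds a base strong enough to epimerise C3 or expel O1, since the methoxide released is quenched by the acidic triketone.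

Step 19
Reactants: 41 ring-closed methyl ester
Product: 42 (3S)-3-[(2R,3S,6R)-6-{[(1R,3S)-2,2-dimethyl-3-(prop-1-en-2-yl)cyclobutyl]methyl}-4-hydroxy-2,3-dimethyl-6-(3-methylbut-2-en-1-yl)-5,7-dioxo-3,5,6,7-tetrahydro-2H-chromen-8-yl]-3-phenylpropanoic acid (CNP0328119.1)
Conditions: Me3SnOH (5 equiv), ClCH2CH2Cl, 70 °C; 0.1 M HCl work-up
Reagents that add atoms: trimethyltin hydroxide, C[Sn](C)(C)O
Why: Tin-hydroxide-mediated hydrolysis of the unhindered methyl ester is close to neutral, so the cis-2,3-dimethyl ring B and the acid-sensitive alkenes should survive.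

Compound list
1 | (1S,5S)-4,6,6-trimethylbicyclo[3.1.1]hept-3-en-2-one, (1S)-(−)-verbenone | CC1=CC(=O)[C@H]2C[C@@H]1C2(C)C | starting material
2 | (1S,3R)-3-acetyl-2,2-dimethylcyclobutane-1-carboxylic acid (cis) | CC(=O)[C@@H]1C[C@H](C(=O)O)C1(C)C | intermediate
3 | (1S,3S)-2,2-dimethyl-3-(prop-1-en-2-yl)cyclobutane-1-carboxylic acid (cis) | C=C(C)[C@@H]1C[C@H](C(=O)O)C1(C)C | intermediate
4 | [(1S,3S)-2,2-dimethyl-3-(prop-1-en-2-yl)cyclobutyl]methanol | C=C(C)[C@@H]1C[C@H](CO)C1(C)C | intermediate
5 | (1S,3S)-1-(iodomethyl)-2,2-dimethyl-3-(prop-1-en-2-yl)cyclobutane | C=C(C)[C@@H]1C[C@H](CI)C1(C)C | intermediate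
6 | 2,2,2-tribromoethanol | OCC(Br)(Br)Br | starting material
7 | N,N-di(propan-2-yl)carbamoyl chloride | CC(C)N(C(C)C)C(=O)Cl | starting material
8 | 2,2,2-tribromoethyl N,N-di(propan-2-yl)carbamate | CC(C)N(C(C)C)C(=O)OCC(Br)(Br)Br | intermediate
9 | 1-bromo-3-methylbut-2-ene (prenyl bromide) | CC(C)=CCBr | starting material
10 | lithium 2-{[di(propan-2-yl)carbamoyl]oxy}ethyn-1-ide | [Li]C#COC(=O)N(C(C)C)C(C)C | intermediate (not isolated)
11 | 5-methylhex-4-en-1-yn-1-yl N,N-di(propan-2-yl)carbamate | CC(C)=CCC#COC(=O)N(C(C)C)C(C)C | intermediate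
12 | (S)-4-benzyl-3-propanoyl-1,3-oxazolidin-2-one | CCC(=O)N1[C@@H](Cc2ccccc2)COC1=O | starting material
13 | acetaldehyde | CC=O | starting material
14 | (4S)-4-benzyl-3-{(1Z)-1-[(dibutylboranyl)oxy]prop-1-en-1-yl}-1,3-oxazolidin-2-one | C/C=C(\OB(CCCC)CCCC)N1[C@@H](Cc2ccccc2)COC1=O | intermediate (not isolated)
15 | (4S)-4-benzyl-3-{(2S,3R)-3-[(dibutylboranyl)oxy]-2-methylbutanoyl}-1,3-oxazolidin-2-one | C[C@@H](OB(CCCC)CCCC)[C@H](C)C(=O)N1[C@@H](Cc2ccccc2)COC1=O | intermediate (not isolated)
16 | (4S)-4-benzyl-3-[(2S,3R)-3-hydroxy-2-methylbutanoyl]-1,3-oxazolidin-2-one | C[C@@H](O)[C@H](C)C(=O)N1[C@@H](Cc2ccccc2)COC1=O | intermediate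
17 | methyl (2S,3R)-3-hydroxy-2-methylbutanoate | C[C@@H](O)[C@H](C)C(=O)OC | intermediate
18 | 4-phenyloxane-2,6-dione (3-phenylglutaric anhydride) | O=C1CC(c2ccccc2)CC(=O)O1 | starting material
19 | (3R)-5-oxo-3-phenyl-5-[2-(trimethylsilyl)ethoxy]pentanoic acid | C[Si](C)(C)CCOC(=O)C[C@@H](CC(=O)O)c1ccccc1 | intermediate
20 | bromoacetyl bromide | BrCC(Br)=O | starting material
21 | trimethylsilyl (3R)-3-phenyl-5-[2-(trimethylsilyl)ethoxy]-5-[(trimethylsilyl)oxy]pent-4-enoate (ketene silyl acetal, alkene geometry open) | C[Si](C)(C)CCOC(O[Si](C)(C)C)=C[C@@H](CC(=O)O[Si](C)(C)C)c1ccccc1 | intermediate (not isolated)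
22 | trimethylsilyl (3R)-6-bromo-5-oxo-3-phenyl-4-{[2-(trimethylsilyl)ethoxy]carbonyl}hexanoate (C4 epimers) | C[Si](C)(C)CCOC(=O)C(C(=O)CBr)[C@@H](CC(=O)O[Si](C)(C)C)c1ccccc1 | intermediate (not isolated)
23 | (3R)-6-bromo-5-oxo-3-phenyl-4-{[2-(trimethylsilyl)ethoxy]carbonyl}hexanoic acid (C4 epimers) | C[Si](C)(C)CCOC(=O)C(C(=O)CBr)[C@@H](CC(=O)O)c1ccccc1 | intermediate
24 | methyl (3R)-6-bromo-5-oxo-3-phenyl-4-{[2-(trimethylsilyl)ethoxy]carbonyl}hexanoate (C4 epimers) | C[Si](C)(C)CCOC(=O)C(C(=O)CBr)[C@@H](CC(=O)OC)c1ccccc1 | intermediate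
25 | methyl (3S)-6-bromo-3-phenyl-5-{[(trifluoromethyl)sulfonyl]oxy}-4-{[2-(trimethylsilyl)ethoxy]carbonyl}hex-4-enoate (enol triflate) | C[Si](C)(C)CCOC(=O)C(=C(CBr)OS(=O)(=O)C(F)(F)F)[C@@H](CC(=O)OC)c1ccccc1 | intermediate (not isolated)
26 | methyl (3S)-6-bromo-3-phenyl-4-{[2-(trimethylsilyl)ethoxy]carbonyl}hexa-4,5-dienoate (both allene diastereomers) | C[Si](C)(C)CCOC(=O)C(=C=CBr)[C@@H](CC(=O)OC)c1ccccc1 | intermediate
27 | methyl (3R,5E)-6-bromo-5-{[(2R,3S)-4-methoxy-3-methyl-4-oxobutan-2-yl]oxy}-3-phenyl-4-{[2-(trimethylsilyl)ethoxy]carbonyl}hex-5-enoate (C4 epimers) | C[Si](C)(C)CCOC(=O)C([C@@H](CC(=O)OC)c1ccccc1)/C(O[C@H](C)[C@H](C)C(=O)OC)=C\Br | intermediate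
28 | alkyllithium from 5, {[(1S,3S)-2,2-dimethyl-3-(prop-1-en-2-yl)cyclobutyl]methyl}lithium | C=C(C)[C@@H]1C[C@H](C[Li])C1(C)C | intermediate (not isolated)
29 | bromo{[(1S,3S)-2,2-dimethyl-3-(prop-1-en-2-yl)cyclobutyl]methyl}magnesium | C=C(C)[C@@H]1C[C@H](C[Mg]Br)C1(C)C | intermediate (not isolated)
30 | {[(1S,3S)-2,2-dimethyl-3-(prop-1-en-2-yl)cyclobutyl]methyl}copper | C=C(C)[C@@H]1C[C@H](C[Cu])C1(C)C | intermediate (not isolated)
31 | vinylcopper: 1-{[di(propan-2-yl)carbamoyl]oxy}-2-{[(1R,3S)-2,2-dimethyl-3-(prop-1-en-2-yl)cyclobutyl]methyl}-5-methylhexa-1,4-dien-1-ylcopper, cyclobutylmethyl cis to copper | CC(C)=CC/C(C[C@H]1C[C@@H](C(C)=C)C1(C)C)=C(/[Cu])OC(=O)N(C(C)C)C(C)C | intermediate (not isolated)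
32 | the corresponding vinylzinc bromide, same alkene geometry | CC(C)=CC/C(C[C@H]1C[C@@H](C(C)=C)C1(C)C)=C(/[Zn]Br)OC(=O)N(C(C)C)C(C)C | intermediate (not isolated)
33 | 2-(trimethylsilyl)ethyl ester of 34 (full name in step 14) | C[Si](C)(C)CCOC(=O)C([C@@H](CC(=O)OC)c1ccccc1)/C(O[C@H](C)[C@H](C)C(=O)OC)=C\C(OC(=O)N(C(C)C)C(C)C)=C(\CC=C(C)C)C[C@H]1C[C@@H](C(C)=C)C1(C)C | intermediate
34 | (3E,5E)-5-{[di(propan-2-yl)carbamoyl]oxy}-6-{[(1R,3S)-2,2-dimethyl-3-(prop-1-en-2-yl)cyclobutyl]methyl}-3-{[(2R,3S)-4-methoxy-3-methyl-4-oxobutan-2-yl]oxy}-2-[(1R)-3-methoxy-3-oxo-1-phenylpropyl]-9-methyldeca-3,5,8-trienoic acid (C2 epimers) | OC(=O)C([C@@H](CC(=O)OC)c1ccccc1)/C(O[C@H](C)[C@H](C)C(=O)OC)=C\C(OC(=O)N(C(C)C)C(C)C)=C(\CC=C(C)C)C[C@H]1C[C@@H](C(C)=C)C1(C)C | intermediate (precursor of the key step)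
35 | acid chloride of 34 | ClC(=O)C([C@@H](CC(=O)OC)c1ccccc1)/C(O[C@H](C)[C@H](C)C(=O)OC)=C\C(OC(=O)N(C(C)C)C(C)C)=C(\CC=C(C)C)C[C@H]1C[C@@H](C(C)=C)C1(C)C | intermediate (not isolated)
36 | dienylketene from 35 by loss of HCl (C7=C8 cumulated with C=O; alkene geometries as in 34) | O=C=C([C@@H](CC(=O)OC)c1ccccc1)/C(O[C@H](C)[C@H](C)C(=O)OC)=C\C(OC(=O)N(C(C)C)C(C)C)=C(\CC=C(C)C)C[C@H]1C[C@@H](C(C)=C)C1(C)C | intermediate (not isolated)
37 | ring A dienone (full name in step 16) | C=C(C)[C@@H]1C[C@H](C[C@@]2(CC=C(C)C)C(OC(=O)N(C(C)C)C(C)C)=CC(O[C@H](C)[C@H](C)C(=O)OC)=C([C@@H](CC(=O)OC)c3ccccc3)C2=O)C1(C)C | intermediate (product of the key step)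
38 | chlorobis(cyclopentadienyl)zirconium enolate of 39 (Zr on the C5 oxygen) | C=C(C)[C@@H]1C[C@H](C[C@@]2(CC=C(C)C)C(O[Zr+2]Cl)=CC(O[C@H](C)[C@H](C)C(=O)OC)=C([C@@H](CC(=O)OC)c3ccccc3)C2=O)C1(C)C.c1cc[cH-]c1.c1cc[cH-]c1 | intermediate (not isolated)
39 | ring A 5-hydroxy dienone (full name in step 17) | C=C(C)[C@@H]1C[C@H](C[C@@]2(CC=C(C)C)C(O)=CC(O[C@H](C)[C@H](C)C(=O)OC)=C([C@@H](CC(=O)OC)c3ccccc3)C2=O)C1(C)C | intermediate
40 | sodium enolate of 39 | [Na+].C=C(C)[C@@H]1C[C@H](C[C@@]2(CC=C(C)C)C([O-])=CC(O[C@H](C)[C@H](C)C(=O)OC)=C([C@@H](CC(=O)OC)c3ccccc3)C2=O)C1(C)C | intermediate (not isolated)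
41 | methyl ester of 42 (full name in step 18) | C=C(C)[C@@H]1C[C@H](C[C@@]2(CC=C(C)C)C(=O)C3=C(O)[C@@H](C)[C@@H](C)OC3=C([C@@H](CC(=O)OC)c3ccccc3)C2=O)C1(C)C | intermediate
42 | CNP0328119.1 (full name in step 19) | C=C(C)[C@@H]1C[C@H](C[C@@]2(CC=C(C)C)C(=O)C3=C(O)[C@@H](C)[C@@H](C)OC3=C([C@@H](CC(=O)O)c3ccccc3)C2=O)C1(C)C | target

Total step count: 19. Longest linear sequence: 11 steps (steps 9–19, from 3-phenylglutaric anhydride 18).

Steps most likely to fail

Step 13. The risk is a loss of geometric control when the alcohol is added: the hindered secondary alcohol may add slowly, may approach syn to bromine, or the adduct may drift into conjugation under the amine, which would erase the preset C8a=C4a geometry. The fallback reverses the order of the two bond formations and sets out from bromoallene 26. Palladium-catalysed coupling of 26 with vinylzinc bromide 32 (generated as in step 14; Pd(PPh3)4, THF, rt), a known coupling of haloallenes with organozinc reagents, should give the vinylallene ester F1. Amine-catalysed conjugate addition of alcohol 17 to the vinylallene ester F1 is then steered away from the much larger C5 substituent and, after α-protonation, comes back to the route at 33.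

Step 16. The risk is poor facial selectivity in the ring closure, so that the rotation at C6 runs both ways and the C6 epimer is formed beside 37. The fallback sets out from 34 and adds a photochemical recycling loop to the thermal closure. The unwanted epimer, the C6-epimeric dienone F2, is separated and irradiated (366 nm, PhMe, rt, no nucleophile present), which should reopen ring A to dienylketene 36 by the Barton–Quinkert reaction. The ketene recloses in the dark, and repeated separation and irradiation should drain the C6-epimeric dienone F2 into 37, where the route continues.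

Step 17. The risk is over-reduction, that is hydrozirconation of the isopropenyl group or attack at the C7 ketone competing with the hindered carbamate, or incomplete cleavage. The fallback sets out from 37 and replaces reduction by a vinylogous substitution at C5, which in the dienone is the terminus of a doubly vinylogous acyl system. Potassium (E)-benzaldoximate (benzaldoxime, KOt-Bu, THF/DMSO, 0 °C) should displace the carbamate by addition–elimination to give the O-vinyl oxime ether F3. A second equivalent of base fragments the O-vinyl oxime ether F3 to benzonitrile and the C5 enolate, which on mild acidification comes back to the route at 39.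

Further compounds
F1 | step 13 | 2-(trimethylsilyl)ethyl 5-{[di(propan-2-yl)carbamoyl]oxy}-6-{[(1R,3S)-2,2-dimethyl-3-(prop-1-en-2-yl)cyclobutyl]methyl}-2-[(1S)-3-methoxy-3-oxo-1-phenylpropyl]-9-methyldeca-2,3,5,8-tetraenoate (vinylallene ester, both allene diastereomers, C5=C6 geometry as in 33) | C[Si](C)(C)CCOC(=O)C([C@@H](CC(=O)OC)c1ccccc1)=C=C/C(OC(=O)N(C(C)C)C(C)C)=C(/CC=C(C)C)C[C@H]1C[C@@H](C(C)=C)C1(C)C
F2 | step 16 | C6 epimer of dienone 37 (6R) | C=C(C)[C@@H]1C[C@H](C[C@]2(CC=C(C)C)C(OC(=O)N(C(C)C)C(C)C)=CC(O[C@H](C)[C@H](C)C(=O)OC)=C([C@@H](CC(=O)OC)c3ccccc3)C2=O)C1(C)C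
F3 | step 17 | O-vinyl oxime ether of 39 with (E)-benzaldoxime on the C5 oxygen | C=C(C)[C@@H]1C[C@H](C[C@@]2(CC=C(C)C)C(O/N=C/c3ccccc3)=CC(O[C@H](C)[C@H](C)C(=O)OC)=C([C@@H](CC(=O)OC)c3ccccc3)C2=O)C1(C)C
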